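**Retrosynthetic overview**

- The strategy rests on ring B: it carries oxygen on three alternate carbons, and the C1 methine (bearing ring C and the C2/C3-dimethyl chain to ring D) sits on the ring carbon between two of them. Its two remaining CH positions become equivalent once the ethers are cleaved.
- Last C–C bond: C-acylation of the free phloroglucinol ring B with 3-(4-methoxyphenyl)propanoic acid, after BBr3 has cleaved all ethers, so that the ring A methoxy group arrives last and survives.
- Ring B is disconnected into a 3-ethoxy-4-alkylcyclobutenone and ethoxyacetylene (benzannulation through a vinylketene). The cyclobutenone comes from a [2+2] of the chain-bearing ketene with ethoxyacetylene.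
- C1 is set by rhodium/(R)-BINAP aryl addition to an (E)-enoate. C2 and C3 are set by an Ireland–Claisen rearrangement with chirality transfer from (S,E)-pent-3-en-2-ol.
- Ring order: rings A, C and D are bought as anisole units; ring B is the only ring built (step 10).

Key step: step 10

**Remarks**

- Assumption: (S,E)-pent-3-en-2-ol is taken as available as the single enantiomer (otherwise by lipase resolution of the racemate).
- Locants: C1–C4 is the butane chain (C1 on ring B and ring C, C4 on ring D). The target is (1R,2S,3R). Descriptors in names change where CIP priorities change; the spatial arrangement does not.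

**Step 1**
Reactants: 1 (S,E)-pent-3-en-2-ol; 2 3-(4-methoxyphenyl)propanoic acid
Product: 3 (S,E)-pent-3-en-2-yl 3-(4-methoxyphenyl)propanoate
Conditions: DCC, DMAP (cat.), CH2Cl2, 0 → 20 °C
Reagents that add atoms: none
Why: Steglich esterification acylates the allylic alcohol at oxygen, so the C–O bond and its (S) configuration are untouched.

**Step 2**
Reactants: 3 (S,E)-pent-3-en-2-yl 3-(4-methoxyphenyl)propanoate
Product: 6 (2R,3R,E)-2-(4-methoxybenzyl)-3-methylhex-4-enoic acid, via silyl ketene acetal 4 (not isolated), via silyl ester 5 (not isolated)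
Conditions: LiN(iPr)2, THF, −78 °C; Me3SiCl/Et3N, −78 → 60 °C; then 1 M HCl
Reagents that add atoms: none
Why: Ireland–Claisen rearrangement, in which kinetic enolisation in THF without HMPA puts the CH2Ar group cis to the allylic oxygen and the chair transition state with the carbinol methyl equatorial transfers the (S) centre to the 2,3-anti (2R,3R) acid with an (E)-alkene.

**Step 3**
Reactants: 6 (2R,3R,E)-2-(4-methoxybenzyl)-3-methylhex-4-enoic acid
Product: 7 (2R,3R,E)-2-(4-methoxybenzyl)-3-methylhex-4-en-1-ol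
Conditions: LiAlH4, THF, 0 → 20 °C
Reagents that add atoms: none
Why: Hydride reduction of the carboxylic acid to the primary alcohol leaves the isolated alkene and both stereocentres alone.

**Step 4**
Reactants: 7 (2R,3R,E)-2-(4-methoxybenzyl)-3-methylhex-4-en-1-ol
Product: 8 (2R,3R,E)-2-(4-methoxybenzyl)-3-methylhex-4-en-1-yl 4-methylbenzenesulfonate
Conditions: TsCl, Et3N, DMAP (cat.), CH2Cl2, 0 → 20 °C
Reagents that add atoms: p-toluenesulfonyl chloride, Cc1ccc(S(=O)(=O)Cl)cc1
Why: Sulfonylation of the unhindered primary alcohol gives the leaving group for the deoxygenation.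

**Step 5**
Reactants: 8 (2R,3R,E)-2-(4-methoxybenzyl)-3-methylhex-4-en-1-yl 4-methylbenzenesulfonate
Product: 9 1-[(2R,3S,E)-2,3-dimethylhex-4-en-1-yl]-4-methoxybenzene
Conditions: LiEt3BH, THF, 0 → 20 °C
Reagents that add atoms: none
Why: SN2 displacement of the primary tosylate by the strongly nucleophilic borohydride turns CH2OTs into the C3 methyl group without touching C2 or C3.

**Step 6**
Reactants: 9 1-[(2R,3S,E)-2,3-dimethylhex-4-en-1-yl]-4-methoxybenzene; 10 methyl acrylate
Product: 11 methyl (4S,5R,E)-6-(4-methoxyphenyl)-4,5-dimethylhex-2-enoate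
Conditions: second-generation Hoveyda–Grubbs catalyst RuCl2(H2IMes)(=CH-C6H4-2-OiPr) (5 mol %), methyl acrylate (5 equiv), CH2Cl2, 40 °C
Reagents that add atoms: none
Why: Olefin cross-metathesis of the propenyl group with the electron-poor acrylate, which does not homodimerise, should give the (E)-enoate and is driven by loss of propene.

**Step 7**
Reactants: 11 methyl (4S,5R,E)-6-(4-methoxyphenyl)-4,5-dimethylhex-2-enoate; 12 4-methoxyphenylboronic acid
Product: 13 methyl (3R,4S,5R)-3,6-bis(4-methoxyphenyl)-4,5-dimethylhexanoate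
Conditions: Rh(acac)(C2H4)2 (3 mol %), (R)-BINAP, 12 (4 equiv), dioxane/H2O 10:1, 100 °C
Reagents that add atoms: none
Why: Hayashi–Miyaura 1,4-addition, in which the aryl–rhodium–(R)-BINAP species is expected by the accepted facial model to bind the 2-re face of the (E)-enoate and deliver ring C to C3 to give (3R) under catalyst control, with a diene-free rhodium precursor chosen so that no ligand-free background addition competes.

**Step 8**
Reactants: 13 methyl (3R,4S,5R)-3,6-bis(4-methoxyphenyl)-4,5-dimethylhexanoate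
Product: 14 (3R,4S,5R)-3,6-bis(4-methoxyphenyl)-4,5-dimethylhexanoic acid
Conditions: LiOH, THF/MeOH/H2O, 20 °C; then 1 M HCl
Reagents that add atoms: lithium hydroxide, [Li+].[OH-]
Why: Saponification of the methyl ester, with no stereocentre α to the carbonyl that could epimerise.

**Step 9**
Reactants: 14 (3R,4S,5R)-3,6-bis(4-methoxyphenyl)-4,5-dimethylhexanoic acid; 15 ethoxyacetylene
Product: 18 3-ethoxy-4-[(1S,2S,3R)-1,4-bis(4-methoxyphenyl)-2,3-dimethylbutyl]cyclobut-2-en-1-one (ring carbon C4 as both epimers), via acid chloride 16 (not isolated), via alkylketene 17 (not isolated)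
Conditions: (COCl)2, DMF (cat.), CH2Cl2, 0 → 20 °C, evaporate; then 15 (3 equiv), Et3N, Et2O, 0 → 20 °C, slow addition of the acid chloride
Reagents that add atoms: none
Why: Dehydrochlorination of the acid chloride gives the monoalkylketene, which is trapped as it forms by excess ethoxyacetylene in a ketene–alkyne [2+2] cycloaddition (alkyne CH to the ketene carbonyl carbon); the new ring stereocentre is of no consequence because it becomes aromatic in step 10.

**Step 10**
Reactants: 18 3-ethoxy-4-[(1S,2S,3R)-1,4-bis(4-methoxyphenyl)-2,3-dimethylbutyl]cyclobut-2-en-1-one; 15 ethoxyacetylene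
Product: 23 2-[(1R,2S,3R)-1,4-bis(4-methoxyphenyl)-2,3-dimethylbutyl]-3,5-diethoxyphenol, via vinylketene 19 (not isolated), via 4-vinylcyclobutenone 20 (not isolated), via dienylketene 21 (not isolated), via cyclohexadienone 22 (not isolated)
Conditions: 15 (4 equiv, in two portions), toluene, sealed tube, 85–95 °C
Reagents that add atoms: none
Why: Heating opens 18 by conrotatory 4π ring opening (chain rotating outward) to vinylketene 19, which adds ethoxyacetylene in a [2+2] cycloaddition to give 20, and a second 4π opening gives dienylketene 21. Ring B then closes by disrotatory 6π electrocyclisation between the ketene carbonyl carbon and the chain-bearing terminal carbon, and dienone 22 tautomerises to the phenol; this is the benzannulation of cyclobutenones with alkoxyacetylenes (Danheiser benzannulation). No stereocentre is formed, since both epimers of 18 converge on the same aromatic ring and C1–C3 lie outside the reacting π system with no acidifying group next to them. The selectivity needed is the orientation of the ketene–alkyne [2+2], and the polarisation of the ynol ether secures it: its nucleophilic CH carbon bonds to the electrophilic ketene carbonyl carbon, which puts the three oxygens on alternate carbons and the chain between OH and OEt. The bath is held below about 100 °C because ethoxyacetylene loses ethylene to ketene above that.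

**Step 11**
Reactants: 23 2-[(1R,2S,3R)-1,4-bis(4-methoxyphenyl)-2,3-dimethylbutyl]-3,5-diethoxyphenol
Product: 24 2-[(1R,2S,3R)-1,4-bis(4-hydroxyphenyl)-2,3-dimethylbutyl]benzene-1,3,5-triol
Conditions: BBr3 (8 equiv), CH2Cl2, −78 → 20 °C; then ice/H2O, argon
Reagents that add atoms: none
Why: BBr3 ether cleavage (boron–oxygen complexation, then bromide attack on the methyl and ethyl groups) frees all five phenols without touching the carbon stereocentres, and the cold quench limits protonation of the electron-rich ring B.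

**Step 12**
Reactants: 24 2-[(1R,2S,3R)-1,4-bis(4-hydroxyphenyl)-2,3-dimethylbutyl]benzene-1,3,5-triol; 2 3-(4-methoxyphenyl)propanoic acid
Product: 25 1-{3-[(1R,2S,3R)-1,4-bis(4-hydroxyphenyl)-2,3-dimethylbutyl]-2,4,6-trihydroxyphenyl}-3-(4-methoxyphenyl)propan-1-one (target)
Conditions: 2 (1.1 equiv), BF3·OEt2 (neat), 80 °C; then aq. NaOAc
Reagents that add atoms: none
Why: BF3-mediated Friedel–Crafts C-acylation with the free acid goes to the phloroglucinol ring B, by far the most nucleophilic arene, at either of its two equivalent free positions, and the chelated ketone formed deactivates the ring against a second acylation.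

**Compound list**

1 | (S,E)-pent-3-en-2-ol | C/C=C/[C@H](C)O | starting material
2 | 3-(4-methoxyphenyl)propanoic acid | COc1ccc(CCC(=O)O)cc1 | starting material
3 | (S,E)-pent-3-en-2-yl 3-(4-methoxyphenyl)propanoate | C/C=C/[C@H](C)OC(=O)CCc1ccc(OC)cc1 | intermediate
4 | (E)-trimethylsilyl ketene acetal of 3 (CH2Ar cis to the pentenyloxy oxygen) | C/C=C/[C@H](C)O/C(O[Si](C)(C)C)=C\Cc1ccc(OC)cc1 | intermediate
5 | trimethylsilyl (2R,3R,E)-2-(4-methoxybenzyl)-3-methylhex-4-enoate | C/C=C/[C@@H](C)[C@H](C(=O)O[Si](C)(C)C)Cc1ccc(OC)cc1 | intermediate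
6 | (2R,3R,E)-2-(4-methoxybenzyl)-3-methylhex-4-enoic acid | C/C=C/[C@@H](C)[C@H](C(=O)O)Cc1ccc(OC)cc1 | intermediate
7 | (2R,3R,E)-2-(4-methoxybenzyl)-3-methylhex-4-en-1-ol | C/C=C/[C@@H](C)[C@H](CO)Cc1ccc(OC)cc1 | intermediate
8 | (2R,3R,E)-2-(4-methoxybenzyl)-3-methylhex-4-en-1-yl 4-methylbenzenesulfonate | C/C=C/[C@@H](C)[C@H](COS(=O)(=O)c1ccc(C)cc1)Cc1ccc(OC)cc1 | intermediate
9 | 1-[(2R,3S,E)-2,3-dimethylhex-4-en-1-yl]-4-methoxybenzene | C/C=C/[C@@H](C)[C@H](C)Cc1ccc(OC)cc1 | intermediate
10 | methyl acrylate | C=CC(=O)OC | starting material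
11 | methyl (4S,5R,E)-6-(4-methoxyphenyl)-4,5-dimethylhex-2-enoate | COC(=O)/C=C/[C@@H](C)[C@H](C)Cc1ccc(OC)cc1 | intermediate
12 | 4-methoxyphenylboronic acid | COc1ccc(B(O)O)cc1 | starting material
13 | methyl (3R,4S,5R)-3,6-bis(4-methoxyphenyl)-4,5-dimethylhexanoate | COC(=O)C[C@@H](c1ccc(OC)cc1)[C@@H](C)[C@H](C)Cc1ccc(OC)cc1 | intermediate
14 | (3R,4S,5R)-3,6-bis(4-methoxyphenyl)-4,5-dimethylhexanoic acid | OC(=O)C[C@@H](c1ccc(OC)cc1)[C@@H](C)[C@H](C)Cc1ccc(OC)cc1 | intermediate
15 | ethoxyacetylene | CCOC#C | starting material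
16 | (3R,4S,5R)-3,6-bis(4-methoxyphenyl)-4,5-dimethylhexanoyl chloride | ClC(=O)C[C@@H](c1ccc(OC)cc1)[C@@H](C)[C@H](C)Cc1ccc(OC)cc1 | intermediate
17 | (3S,4S,5R)-3,6-bis(4-methoxyphenyl)-4,5-dimethylhex-1-en-1-one (monoalkylketene) | O=C=C[C@@H](c1ccc(OC)cc1)[C@@H](C)[C@H](C)Cc1ccc(OC)cc1 | intermediate
18 | 3-ethoxy-4-[(1S,2S,3R)-1,4-bis(4-methoxyphenyl)-2,3-dimethylbutyl]cyclobut-2-en-1-one (C4 epimers) | CCOC1=CC(=O)C1[C@@H](c1ccc(OC)cc1)[C@@H](C)[C@H](C)Cc1ccc(OC)cc1 | intermediate
19 | (3Z,5S,6S,7R)-3-ethoxy-5,8-bis(4-methoxyphenyl)-6,7-dimethylocta-1,3-dien-1-one (vinylketene) | O=C=C/C(OCC)=C/[C@@H](c1ccc(OC)cc1)[C@@H](C)[C@H](C)Cc1ccc(OC)cc1 | intermediate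
20 | 3-ethoxy-4-[(Z)-1-ethoxy-3,6-bis(4-methoxyphenyl)-4,5-dimethylhex-1-en-1-yl]cyclobut-2-en-1-one (ring C4 epimers) | CCOC1=CC(=O)C1/C(OCC)=C/[C@@H](c1ccc(OC)cc1)[C@@H](C)[C@H](C)Cc1ccc(OC)cc1 | intermediate
21 | 3,5-diethoxy-7,10-bis(4-methoxyphenyl)-8,9-dimethyldeca-1,3,5-trien-1-one (dienylketene, central alkene cis) | O=C=C/C(OCC)=C\C(OCC)=C\[C@@H](c1ccc(OC)cc1)[C@@H](C)[C@H](C)Cc1ccc(OC)cc1 | intermediate
22 | 6-[1,4-bis(4-methoxyphenyl)-2,3-dimethylbutyl]-3,5-diethoxycyclohexa-2,4-dien-1-one (C6 epimers) | O=C1C=C(OCC)C=C(OCC)C1[C@@H](c1ccc(OC)cc1)[C@@H](C)[C@H](C)Cc1ccc(OC)cc1 | intermediate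
23 | 2-[(1R,2S,3R)-1,4-bis(4-methoxyphenyl)-2,3-dimethylbutyl]-3,5-diethoxyphenol | CCOc1cc(OCC)c([C@@H](c2ccc(OC)cc2)[C@@H](C)[C@H](C)Cc2ccc(OC)cc2)c(O)c1 | intermediate
24 | 2-[(1R,2S,3R)-1,4-bis(4-hydroxyphenyl)-2,3-dimethylbutyl]benzene-1,3,5-triol | Oc1cc(O)c([C@@H](c2ccc(O)cc2)[C@@H](C)[C@H](C)Cc2ccc(O)cc2)c(O)c1 | intermediate
25 | 1-{3-[(1R,2S,3R)-1,4-bis(4-hydroxyphenyl)-2,3-dimethylbutyl]-2,4,6-trihydroxyphenyl}-3-(4-methoxyphenyl)propan-1-one | COc1ccc(CCC(=O)c2c(O)cc(O)c([C@@H](c3ccc(O)cc3)[C@@H](C)[C@H](C)Cc3ccc(O)cc3)c2O)cc1 | target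

**Step count**

Total: 12 steps. Longest linear sequence: 12 steps (1 and 2 to 25).

**Steps most likely to fail**

1. Step 10 (benzannulation). The ethoxy group stabilises cyclobutenone 18 as a vinylogous ester, so its ring opening may need temperatures at which ethoxyacetylene fragments to ketene and ethylene. The vinylketene may also dimerise or acylate the product phenol before the alkyne traps it. Fallback (ring B brought in preformed; sets out from 9, returns at 24):
   - Ozonolysis of 9 (O3, CH2Cl2, −78 °C; Me2S) should give (2S,3R)-4-(4-methoxyphenyl)-2,3-dimethylbutanal F1.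
   - 4-MeOC6H4MgBr (THF, −78 °C) should give (2S,3R)-1,4-bis(4-methoxyphenyl)-2,3-dimethylbutan-1-ol F2 as a mixture at C1.
   - Ionisation (HBF4·OEt2, CH2Cl2, −40 °C) with excess 1,3,5-trimethoxybenzene should give 2-[(1R,2S,3R)-1,4-bis(4-methoxyphenyl)-2,3-dimethylbutyl]-1,3,5-trimethoxybenzene F3 by Friedel–Crafts alkylation. The p-methoxybenzylic cation should adopt the conformer with the C2–H bond in its plane (allylic strain) and be attacked anti to the larger C3 branch, which corresponds to (1R).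
   - BBr3 then cleaves the five methyl ethers to give 24.

2. Step 7 (rhodium-catalysed aryl addition). Insertion into the γ-branched enoate may be slow, so protodeboronation uses up the boronic acid. Facial control may also be incomplete if the ligand and the C4 stereocentre are mismatched. Fallback (auxiliary control; sets out from 11, returns at 14):
   - LiOH should give (4S,5R,E)-6-(4-methoxyphenyl)-4,5-dimethylhex-2-enoic acid F4.
   - Pivaloyl chloride/Et3N (THF, −20 °C) converts it into the pivaloyl mixed anhydride F5, which acylates (R)-4-phenyloxazolidin-2-one (LiCl, Et3N) to give (R)-3-[(4S,5R,E)-6-(4-methoxyphenyl)-4,5-dimethylhex-2-enoyl]-4-phenyloxazolidin-2-one F6.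
   - 4-MeOC6H4MgBr with CuBr·SMe2 (THF/Me2S, −40 → −20 °C) should add anti to the auxiliary phenyl group of the chelated syn-s-cis imide and give (R)-3-[(3R,4S,5R)-3,6-bis(4-methoxyphenyl)-4,5-dimethylhexanoyl]-4-phenyloxazolidin-2-one F7.
   - LiOH/H2O2 (THF/H2O, 0 °C; Na2SO3; HCl) releases 14 and the auxiliary.

3. Step 12 (acylation). Hot BF3·OEt2 may acylate the phenols of rings C and D at oxygen or acylate ring B twice. It may also protonate ring B at the carbon bearing C1 and cause loss of the benzylic substituent. Fallback (Hoesch reaction; sets out from 24, returns at 25):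
   - 24 and 3-(4-methoxyphenyl)propanenitrile (ZnCl2, HCl gas, Et2O, 0 °C) should give the ring B ketimine 1-{3-[(1R,2S,3R)-1,4-bis(4-hydroxyphenyl)-2,3-dimethylbutyl]-2,4,6-trihydroxyphenyl}-3-(4-methoxyphenyl)propan-1-imine F8 as its hydrochloride.
   - Hydrolysis of the hydrochloride in warm water gives 25.

**Further compounds**

F1 | step 10 | (2S,3R)-4-(4-methoxyphenyl)-2,3-dimethylbutanal | O=C[C@@H](C)[C@H](C)Cc1ccc(OC)cc1
F2 | step 10 | (2S,3R)-1,4-bis(4-methoxyphenyl)-2,3-dimethylbutan-1-ol (C1 epimers) | OC(c1ccc(OC)cc1)[C@@H](C)[C@H](C)Cc1ccc(OC)cc1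
F3 | step 10 | 2-[(1R,2S,3R)-1,4-bis(4-methoxyphenyl)-2,3-dimethylbutyl]-1,3,5-trimethoxybenzene | COc1cc(OC)c([C@@H](c2ccc(OC)cc2)[C@@H](C)[C@H](C)Cc2ccc(OC)cc2)c(OC)c1
F4 | step 7 | (4S,5R,E)-6-(4-methoxyphenyl)-4,5-dimethylhex-2-enoic acid | OC(=O)/C=C/[C@@H](C)[C@H](C)Cc1ccc(OC)cc1
F5 | step 7 | (4S,5R,E)-6-(4-methoxyphenyl)-4,5-dimethylhex-2-enoic pivalic anhydride | CC(C)(C)C(=O)OC(=O)/C=C/[C@@H](C)[C@H](C)Cc1ccc(OC)cc1
F6 | step 7 | (R)-3-[(4S,5R,E)-6-(4-methoxyphenyl)-4,5-dimethylhex-2-enoyl]-4-phenyloxazolidin-2-one | O=C1OC[C@@H](c2ccccc2)N1C(=O)/C=C/[C@@H](C)[C@H](C)Cc1ccc(OC)cc1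
F7 | step 7 | (R)-3-[(3R,4S,5R)-3,6-bis(4-methoxyphenyl)-4,5-dimethylhexanoyl]-4-phenyloxazolidin-2-one | O=C1OC[C@@H](c2ccccc2)N1C(=O)C[C@@H](c1ccc(OC)cc1)[C@@H](C)[C@H](C)Cc1ccc(OC)cc1
F8 | step 12 | 1-{3-[(1R,2S,3R)-1,4-bis(4-hydroxyphenyl)-2,3-dimethylbutyl]-2,4,6-trihydroxyphenyl}-3-(4-methoxyphenyl)propan-1-imine | COc1ccc(CCC(=N)c2c(O)cc(O)c([C@@H](c3ccc(O)cc3)[C@@H](C)[C@H](C)Cc3ccc(O)cc3)c2O)cc1
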